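## Structural features

The target is a C37 carotenoid-type butenolide in which three rings, A, B and C, sit on one conjugated chain. Ring A is a cyclohexane (C1 gem-dimethyl, C3 secondary hydroxyl, C5 tertiary hydroxyl with methyl, C6 tertiary hydroxyl) of configuration 3S,5R,6R. Its C5 and C6 hydroxyls are trans; the C6 hydroxyl is cis and the C5 hydroxyl trans to the C3 hydroxyl; the two tertiary carbinols are adjacent and C6 is also neopentyl. C6 carries an (E)-vinylene that ends at C3 of ring C, a furan-2(5H)-one (O1, C2 carbonyl, C3, C4–H, C5) whose C5 bears a (Z)-ylidene. From the ylidene, four E double bonds with a methyl on each terminal olefin run to an alkyne on the tetrasubstituted olefinic carbon of ring B. Ring B is a 4-hydroxy-2,6,6-trimethylcyclohexene whose single stereocentre (R) has the same spatial sense as C3 of ring A, so both rings can come from one chiral ketone. Fragile elements are the base- and light-sensitive ylidenebutenolide, the polyenyne, the tertiary allylic alcohol at C6 (ionisation under acid) and any terminal alkyne conjugated to the polyene on the way. The real difficulties are the contiguous tertiary diol of ring A in a fixed relation to C3, and the closure of ring C with a Z exocyclic double bond without scrambling the chain. The key step uses the fact that O1–C5(=CH)–C4H=C3 of ring C is the cyclised form of a 2-en-4-ynoic acid, and that the chain between ring C and the ring B alkyne is locally symmetric, so it can end in an alkyne on both sides.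

## Logic of the disconnections

26 to 19 and 25. The bond cut is the sp2–sp2 single bond between C3 of ring C and the vinyl carbon attached to ring A. This is the one place where ring C offers a natural electrophile (an α-bromo enone carbon), and it splits the molecule into two hemispheres of similar size. All four hydroxyls can stay free, so nothing has to be removed from the finished polyene. The forward step must be a neutral cross-coupling that keeps the E stannane geometry and the Z ylidene.

19 to 15 and 17 (key disconnection). The bonds cut are C4–C5 and O1–C5 of ring C. This removes the ring, the Z exocyclic double bond and the C3 handle at once and leaves a linear terminal alkyne plus a three-carbon dibromo acid. Forward, coupling must occur only at the β-bromine, the acid must close 5-exo and not 6-endo, addition across the alkyne must be anti, and the α-bromine must survive.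

17 to 16. Two C–Br bonds are cut. The forward step must be an anti addition so that the β-bromine ends cis to the carboxyl group.

15 to 14. One O–Si and one C(sp)–Si bond are cut. Both silyl groups serve only the chain assembly; removing them together before the key step means no deprotection follows the last coupling. The demand is that fluoride leaves the tetraenediyne intact.

14 to 10 and 13. The cut is the C5=C6 double bond of the dodecatetraenediyne chain. Each fragment holds one of the two identical methyl-enyne termini, and the two chain ends differ from the start (one bonded to ring B, one silylated). No statistical mono-functionalisation of a symmetric diyne is therefore needed. The forward olefination must be E-selective and must not scramble the trisubstituted double bond of the phosphonate anion.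

13 to 8 and 11 (through 12). The cut is the C2=C3 double bond of the dienynal. The two central chain carbons come from the mono-acetal of glyoxal, so its two aldehyde carbons are used one at a time. The demands are an anhydrous aldehyde and an acetal hydrolysis mild enough for the C-silyl alkyne.

10 to 3 and 9. The cut is the sp2–sp bond between ring B and the alkyne. The same C5 phosphonate family that builds 13 is used again, so both halves of the locally symmetric chain share 8. The coupling must work at a hindered tetrasubstituted enol triflate with phosphonate and silyl ether as spectators.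

9 to 8, 7, 6 and 4 (through 5). The bonds cut are C(sp)–Si, C–P, C–Br and again C(sp)–Si. The silyl cap keeps the acetylenic proton away from the phosphonate carbanion, and the E geometry of 4 is carried through unchanged.

25 to 24. The C–Sn and C–H bonds across the alkyne are cut. The forward hydrostannation must be syn and place tin on the terminal carbon.

24 to 23. The C5–O bond is cut (water as the oxygen source). A trans diol comes from an epoxide by inversion at one carbon. Water must attack C5 and not C6.

23 to 22. The two C–O bonds of the epoxide are cut. The C3 hydroxyl selects the face, and the epoxide oxygen becomes the C6 hydroxyl, which is therefore cis to the C3 hydroxyl.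

22 to 21, and 21 to 3 and 20. O–Si and C–Si bonds are removed, then the sp2–sp bond between ring A and its alkyne is cut. The coupling conditions of the ring B side are reused.

3 to 2 to 1. The C–O bond of the triflate and the O–Si bond are cut. Both ring fragments derive from 3; the C6 stereocentre of 1 is given up on purpose and only C4 is kept. Enolisation is possible in one direction only.

## Other disconnections considered

Alternative 1: The cut is the pair of C–O bonds at C3 and C6 of ring A, traced back to oxygen adding across a cyclohexadiene. Forward, safranal A1 would be converted into the silylethynyl diene A2, and photosensitised singlet oxygen would add [4+2] across the diene termini to give the endoperoxide A3. O–O reduction would give the cis-enediol A4, and the C5 hydroxyl would then be added trans to both oxygens by an anti epoxidation and hydride opening on A4.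
- In its favour: the cis relation of the C3 and C6 oxygens is fixed by the suprafacial cycloaddition. On this point it is better than the chosen plan, which depends on a hydroxyl-directed epoxidation. The starting material is cheap, and no tetrasubstituted epoxide has to be hydrolysed.
- Against it here: A2 is achiral, so A3 would form as a racemate and a resolution would be needed. The ene reaction of singlet oxygen at the ring methyl would compete. The diene terminus bearing the alkyne is neopentyl. The later C5 oxygenation must go against two hydroxyls without any direction.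
- Comparison: two C–O bonds per step are formed in both plans. The alternative is superior in relative stereocontrol and inferior in absolute stereocontrol, since the chosen plan takes both rings from one chiral ketone. The step count for ring A would be similar before resolution and higher after it. Ring C would be built the same way.

Alternative 2: The cut is the triple bond between ring B and the chain, made by inserting one carbon into a ketone. Forward, the lithiated silyl diazomethane reagent would add to the carbonyl of dienone A5; loss of silanolate and nitrogen would give an alkylidene carbene, and 1,2-shift of an alkenyl group would give the enyne acetal A6.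
- In its favour: no palladium, copper or triflate is needed. Either alkenyl group may migrate with the same result, so in regiochemical certainty it equals the chosen coupling of 3. The chain olefin geometry is untouched.
- Against it here: A5 must first be assembled by acylation at the hindered ring B carbon, where the chosen plan needs one coupling. The carbonyl lies between a tetrasubstituted olefin and a gem-dimethyl group, so addition would be slow. Carbene C–H insertion into a ring methyl and cyclopropanation are plausible side paths. A6 holds only five of the twelve chain carbons, so the rest is still added linearly.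
- Comparison: the same ring B enyne results. The mechanism is a carbene rearrangement against a cross-coupling. Step economy would be worse by about three steps. On freedom from transition metals the alternative is the better.

Alternative 3: The cut is C2–C3 and C2–O1 of ring C, with the carbonyl carbon coming from carbon monoxide. Forward, zerovalent palladium generated from PdCl2(PPh3)2 would insert into the C–I bond of the (Z)-β-iodo enone A7; CO would insert, and the dienol oxygen of the ketone would trap the acylpalladium to give the ylidenebutenolide A8.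
- In its favour: ring A is already attached when the ring closes, so no organotin reagent and no final Stille coupling are needed; on this point it is better. One ring and two bonds are formed, equal to the chosen key step.
- Against it here: A7 needs a regio- and stereodefined hydroiodination of an ynone and must enolise towards C5 in the right geometry. The Z ylidene would rest on equilibration and not on the mechanism. A8 holds only the first five chain carbons, so the polyene would have to be grown on a base-sensitive ylidenebutenolide, with two silyl ethers to remove at the very end. A free tertiary diol would be exposed to CO and palladium.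
- Comparison: the same ring results. The chosen plan fixes the geometry through anti addition and brings the whole chain in one step. After the key step the alternative would need about four more steps against one.

Key step: step 12

Assumption (remark on the chemistry): anhydrous 2,2-dimethoxyacetaldehyde 11, the commercial mono-acetal of glyoxal, supplies the two central chain carbons in place of free glyoxal; it is dried by extraction and distillation before use.

## Steps

Step 1
Reactants: 1 (4R,6R)-4-hydroxy-2,2,6-trimethylcyclohexan-1-one (actinol)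
Product: 2 (4R,6R)-4-[(tert-butyldimethylsilyl)oxy]-2,2,6-trimethylcyclohexan-1-one
Conditions: TBSCl, imidazole, DMF, rt
Reagents that add atoms: tert-butyldimethylsilyl chloride, CC(C)(C)[Si](C)(C)Cl
Why: Imidazole-promoted silylation of the only hydroxyl (secondary, unhindered); the ketone and both stereocentres are untouched.

Step 2
Reactants: 2 (4R,6R)-4-[(tert-butyldimethylsilyl)oxy]-2,2,6-trimethylcyclohexan-1-one
Product: 3 (4R)-4-[(tert-butyldimethylsilyl)oxy]-2,6,6-trimethylcyclohex-1-en-1-yl trifluoromethanesulfonate
Conditions: LDA, THF, −78 to 0 °C; PhNTf2, 0 °C to rt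
Reagents that add atoms: N-phenylbis(trifluoromethanesulfonimide), O=S(=O)(N(c1ccccc1)S(=O)(=O)C(F)(F)F)C(F)(F)F
Why: The ketone can enolise only towards C6 because C2 is quaternary, so deprotonation and O-sulfonylation give a single tetrasubstituted enol triflate; the C6 stereocentre is given up by design and C4 is unaffected.

Step 3
Reactants: 4 (2E)-3-methylpent-2-en-4-yn-1-ol
Product: 6 (2E)-3-methyl-5-(trimethylsilyl)pent-2-en-4-yn-1-ol, via bis-silylated enynol 5 (not isolated)
Conditions: EtMgBr (2.2 equiv), THF, 0 to 40 °C; TMSCl (2.2 equiv), rt; then 1 M H2SO4, rt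
Reagents that add atoms: chlorotrimethylsilane, C[Si](C)(C)Cl
Why: Double deprotonation and silylation at oxygen and at the alkyne carbon, then selective acid hydrolysis of the labile silyl ether in the work-up, is the standard capping of a terminal alkyne; the E double bond is not involved.

Step 4
Reactants: 6 (2E)-3-methyl-5-(trimethylsilyl)pent-2-en-4-yn-1-ol
Product: 7 [(3E)-5-bromo-3-methylpent-3-en-1-yn-1-yl]trimethylsilane
Conditions: PBr3 (0.4 equiv), pyridine (cat.), Et2O, 0 °C
Reagents that add atoms: phosphorus tribromide, BrP(Br)Br
Why: Bromide displaces the phosphite ester of the primary allylic alcohol by SN2 at 0 °C, with retention of the E trisubstituted double bond.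

Step 5
Reactants: 7 [(3E)-5-bromo-3-methylpent-3-en-1-yn-1-yl]trimethylsilane
Product: 8 diethyl [(2E)-3-methyl-5-(trimethylsilyl)pent-2-en-4-yn-1-yl]phosphonate
Conditions: P(OEt)3 (neat), 100 °C
Reagents that add atoms: triethyl phosphite, CCOP(OCC)OCC
Why: Michaelis–Arbuzov reaction of a primary allylic bromide; the C-silyl group later keeps the acetylenic position from being deprotonated during olefination.

Step 6
Reactants: 8 diethyl [(2E)-3-methyl-5-(trimethylsilyl)pent-2-en-4-yn-1-yl]phosphonate
Product: 9 diethyl [(2E)-3-methylpent-2-en-4-yn-1-yl]phosphonate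
Conditions: K2CO3 (0.2 equiv), MeOH, 0 °C to rt
Reagents that add atoms: none
Why: Carbonate-catalysed methanolysis of the alkynyl C–Si bond is fast and leaves the phosphonate ester and the E olefin untouched.

Step 7
Reactants: 3 (4R)-4-[(tert-butyldimethylsilyl)oxy]-2,6,6-trimethylcyclohex-1-en-1-yl trifluoromethanesulfonate; 9 diethyl [(2E)-3-methylpent-2-en-4-yn-1-yl]phosphonate
Product: 10 diethyl {(2E)-5-[(4R)-4-[(tert-butyldimethylsilyl)oxy]-2,6,6-trimethylcyclohex-1-en-1-yl]-3-methylpent-2-en-4-yn-1-yl}phosphonate
Conditions: Pd(PPh3)4 (5 mol%), CuI (10 mol%), i-Pr2NH, DMF, rt to 40 °C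
Reagents that add atoms: none
Why: Sonogashira coupling of an enol triflate with a terminal alkyne forms the sp2–sp bond of ring B; the amine is too weak to deprotonate the phosphonate and the silyl ether is stable.

Step 8
Reactants: 8 diethyl [(2E)-3-methyl-5-(trimethylsilyl)pent-2-en-4-yn-1-yl]phosphonate; 11 2,2-dimethoxyacetaldehyde
Product: 13 (2E,4E)-5-methyl-7-(trimethylsilyl)hepta-2,4-dien-6-ynal, via dienyne dimethyl acetal 12 (not isolated)
Conditions: NaHMDS, THF, −78 °C; 11, −78 to 0 °C; then 1 M HCl, THF, 0 °C
Reagents that add atoms: water, O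
Why: Horner–Wadsworth–Emmons olefination of the allylic phosphonate carbanion with the free aldehyde of the mono-acetal gives the E disubstituted double bond, the silyl cap prevents deprotonation at the alkyne, and dilute acid hydrolyses the conjugated acetal without cleaving the C–Si bond.

Step 9
Reactants: 10 diethyl {(2E)-5-[(4R)-4-[(tert-butyldimethylsilyl)oxy]-2,6,6-trimethylcyclohex-1-en-1-yl]-3-methylpent-2-en-4-yn-1-yl}phosphonate; 13 (2E,4E)-5-methyl-7-(trimethylsilyl)hepta-2,4-dien-6-ynal
Product: 14 tert-butyl{[(1R)-4-[(3E,5E,7E,9E)-3,10-dimethyl-12-(trimethylsilyl)dodeca-3,5,7,9-tetraene-1,11-diyn-1-yl]-3,5,5-trimethylcyclohex-3-en-1-yl]oxy}dimethylsilane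
Conditions: NaHMDS, THF, −78 to 0 °C, dark
Reagents that add atoms: none
Why: Horner–Wadsworth–Emmons olefination between the stabilised allylic phosphonate anion and the dienynal should give the central E double bond; low temperature and a non-nucleophilic amide base limit E/Z scrambling of the delocalised anion and loss of the C-silyl group, and a minor Z isomer can be removed or isomerised.

Step 10
Reactants: 14 tert-butyl{[(1R)-4-[(3E,5E,7E,9E)-3,10-dimethyl-12-(trimethylsilyl)dodeca-3,5,7,9-tetraene-1,11-diyn-1-yl]-3,5,5-trimethylcyclohex-3-en-1-yl]oxy}dimethylsilane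
Product: 15 (1R)-4-[(3E,5E,7E,9E)-3,10-dimethyldodeca-3,5,7,9-tetraene-1,11-diyn-1-yl]-3,5,5-trimethylcyclohex-3-en-1-ol
Conditions: TBAF (3 equiv), THF, 0 °C to rt, dark
Reagents that add atoms: none
Why: Fluoride cleaves the alkynyl C–Si bond at once and the secondary silyl ether more slowly; doing both here gives the free-hydroxyl terminal alkyne for the key step, so no deprotection is left for the final polyene.

Step 11
Reactants: 16 prop-2-ynoic acid (propiolic acid)
Product: 17 (2E)-2,3-dibromoprop-2-enoic acid
Conditions: Br2 (1.05 equiv), CHCl3, 0 °C to rt, dark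
Reagents that add atoms: bromine, BrBr
Why: Ionic anti addition of bromine to the alkyne in the dark gives the E dibromide, in which the β-bromine is cis to the carboxyl group as needed for lactonisation after coupling.

Step 12
Reactants: 15 (1R)-4-[(3E,5E,7E,9E)-3,10-dimethyldodeca-3,5,7,9-tetraene-1,11-diyn-1-yl]-3,5,5-trimethylcyclohex-3-en-1-ol; 17 (2E)-2,3-dibromoprop-2-enoic acid
Product: 19 (5Z)-3-bromo-5-{(2E,4E,6E,8E)-11-[(4R)-4-hydroxy-2,6,6-trimethylcyclohex-1-en-1-yl]-2,9-dimethylundeca-2,4,6,8-tetraen-10-yn-1-ylidene}furan-2(5H)-one, via bromoenynoic acid 18 (not isolated)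
Conditions: 17 (1.5 equiv), Pd(PPh3)4 (5 mol%), CuI (10 mol%), Et3N (4 equiv), MeCN, rt, dark; 15 added slowly
Reagents that add atoms: none
Why: Tandem Sonogashira coupling and lactonisation, the known way from cis-β-haloacrylic acids and terminal alkynes to (Z)-γ-ylidenebutenolides. Zerovalent palladium inserts into the β C–Br bond of the ammonium salt of 17, the more electrophilic of the two C–Br bonds because it sits at the conjugate position of the acrylate, and the copper acetylide of 15 transmetalates. Reductive elimination forms the C4–C5 bond with retention and gives 18, whose descriptor is 2E because bromine outranks the carboxyl carbon, although alkyne and carboxylate are cis. The carboxylate oxygen then attacks the proximal alkyne carbon of the metal-activated triple bond from the side opposite the metal (monovalent copper or divalent palladium), and protonolysis of the alkenyl–metal bond forms O1–C5 and releases 19; ring C closes in the 5-exo-dig mode. No stereocentre is created; the Z geometry of the ylidene is the direct outcome of the anti oxymetalation and is also the isomer in which the chain avoids C4–H. Closure to the six-membered pyranone (6-endo) is disfavoured because the cis-enynoate holds the oxygen in line with the proximal sp carbon and the mild amine and copper conditions do not polarise the alkyne towards its distal end. The α-bromine survives because oxidative addition there is slower, and an excess of 17 with slow addition of 15 keeps the product bromide from coupling a second time. The free hydroxyl, the internal alkyne and the tetraene take no part.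

Step 13
Reactants: 3 (4R)-4-[(tert-butyldimethylsilyl)oxy]-2,6,6-trimethylcyclohex-1-en-1-yl trifluoromethanesulfonate; 20 ethynyltrimethylsilane
Product: 21 tert-butyldimethyl{[(1R)-3,5,5-trimethyl-4-[(trimethylsilyl)ethynyl]cyclohex-3-en-1-yl]oxy}silane
Conditions: Pd(PPh3)4 (5 mol%), CuI (10 mol%), i-Pr2NH, DMF, rt
Reagents that add atoms: none
Why: Sonogashira coupling of the same enol triflate with the silyl-capped acetylene installs the C6 alkyne of ring A; the cap prevents double coupling.

Step 14
Reactants: 21 tert-butyldimethyl{[(1R)-3,5,5-trimethyl-4-[(trimethylsilyl)ethynyl]cyclohex-3-en-1-yl]oxy}silane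
Product: 22 (1R)-4-ethynyl-3,5,5-trimethylcyclohex-3-en-1-ol
Conditions: TBAF (3 equiv), THF, rt
Reagents that add atoms: none
Why: Fluoride removes both silyl groups and frees the homoallylic hydroxyl that must direct the next step; the tetrasubstituted enyne is inert to fluoride.

Step 15
Reactants: 22 (1R)-4-ethynyl-3,5,5-trimethylcyclohex-3-en-1-ol
Product: 23 (1S,3S,6S)-6-ethynyl-1,5,5-trimethyl-7-oxabicyclo[4.1.0]heptan-3-ol (epoxide oxygen cis to the hydroxyl)
Conditions: VO(acac)2 (5 mol%), t-BuOOH (1.5 equiv, decane), toluene, rt to 40 °C
Reagents that add atoms: tert-butyl hydroperoxide, CC(C)(C)OO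
Why: Vanadium-catalysed hydroxyl-directed epoxidation of a homoallylic alcohol: the C3 alkoxide binds the vanadium peroxide and delivers oxygen to its own ring face, so the epoxide oxygen (the future C6 hydroxyl) should be cis to the C3 hydroxyl and both new stereocentres are set by C3; the undirected reaction is slow and the alkyne is inert.

Step 16
Reactants: 23 (1S,3S,6S)-6-ethynyl-1,5,5-trimethyl-7-oxabicyclo[4.1.0]heptan-3-ol
Product: 24 (1S,2R,4S)-1-ethynyl-2,6,6-trimethylcyclohexane-1,2,4-triol
Conditions: HClO4 (5% aq., cat.), THF/H2O, 0 °C to rt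
Reagents that add atoms: water, O
Why: Acid-catalysed anti opening of the epoxide by water at C5 inverts C5 and retains C6, giving the trans-5,6-diol with the C6 hydroxyl cis and the C5 hydroxyl trans to the C3 hydroxyl; attack at C6 is disfavoured sterically (adjacent gem-dimethyl carbon) and electronically (an alkynyl group destabilises positive charge at the carbon it is attached to).

Step 17
Reactants: 24 (1S,2R,4S)-1-ethynyl-2,6,6-trimethylcyclohexane-1,2,4-triol
Product: 25 (1R,2R,4S)-2,6,6-trimethyl-1-[(E)-2-(tributylstannyl)ethenyl]cyclohexane-1,2,4-triol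
Conditions: Bu3SnH (1.2 equiv), PdCl2(PPh3)2 (3 mol%), THF, 0 °C to rt
Reagents that add atoms: tributyltin hydride, CCCC[SnH](CCCC)CCCC
Why: Palladium-catalysed syn hydrostannation of a terminal alkyne; with a fully substituted propargylic carbon, tin should go to the terminal carbon and give the (E)-β-stannane, free hydroxyls are tolerated, and purification on triethylamine-deactivated silica avoids protodestannylation.

Step 18
Reactants: 19 (5Z)-3-bromo-5-{(2E,4E,6E,8E)-11-[(4R)-4-hydroxy-2,6,6-trimethylcyclohex-1-en-1-yl]-2,9-dimethylundeca-2,4,6,8-tetraen-10-yn-1-ylidene}furan-2(5H)-one; 25 (1R,2R,4S)-2,6,6-trimethyl-1-[(E)-2-(tributylstannyl)ethenyl]cyclohexane-1,2,4-triol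
Product: 26 (5Z)-5-{(2E,4E,6E,8E)-11-[(4R)-4-hydroxy-2,6,6-trimethylcyclohex-1-en-1-yl]-2,9-dimethylundeca-2,4,6,8-tetraen-10-yn-1-ylidene}-3-{(E)-2-[(1R,2R,4S)-1,2,4-trihydroxy-2,6,6-trimethylcyclohexyl]ethenyl}furan-2(5H)-one (target)
Conditions: Pd2(dba)3·CHCl3 (5 mol%), AsPh3 (40 mol%), DMF (degassed), 40 °C, dark
Reagents that add atoms: none
Why: Stille coupling: zerovalent palladium inserts into the electron-poor C3–Br bond, transmetalation from tin is helped by the weakly bound AsPh3, and reductive elimination retains both olefin geometries; the neutral conditions spare the ylidenebutenolide, the tertiary allylic alcohol and the four free hydroxyls, so the coupling product is the target with no stereocentre touched.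

## Compound list

1 | (4R,6R)-4-hydroxy-2,2,6-trimethylcyclohexan-1-one (actinol) | O=C1C(C)(C)C[C@H](O)C[C@H]1C | starting material
2 | (4R,6R)-4-[(tert-butyldimethylsilyl)oxy]-2,2,6-trimethylcyclohexan-1-one | O=C1C(C)(C)C[C@H](O[Si](C)(C)C(C)(C)C)C[C@H]1C | intermediate
3 | (4R)-4-[(tert-butyldimethylsilyl)oxy]-2,6,6-trimethylcyclohex-1-en-1-yl trifluoromethanesulfonate | CC1=C(OS(=O)(=O)C(F)(F)F)C(C)(C)C[C@H](O[Si](C)(C)C(C)(C)C)C1 | intermediate
4 | (2E)-3-methylpent-2-en-4-yn-1-ol | C#C/C(C)=C/CO | starting material
5 | trimethyl{[(2E)-3-methyl-5-(trimethylsilyl)pent-2-en-4-yn-1-yl]oxy}silane | C[Si](C)(C)C#C/C(C)=C/CO[Si](C)(C)C | intermediate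
6 | (2E)-3-methyl-5-(trimethylsilyl)pent-2-en-4-yn-1-ol | C[Si](C)(C)C#C/C(C)=C/CO | intermediate
7 | [(3E)-5-bromo-3-methylpent-3-en-1-yn-1-yl]trimethylsilane | C[Si](C)(C)C#C/C(C)=C/CBr | intermediate
8 | diethyl [(2E)-3-methyl-5-(trimethylsilyl)pent-2-en-4-yn-1-yl]phosphonate | CCOP(=O)(OCC)C/C=C(C)/C#C[Si](C)(C)C | intermediate
9 | diethyl [(2E)-3-methylpent-2-en-4-yn-1-yl]phosphonate | CCOP(=O)(OCC)C/C=C(C)/C#C | intermediate
10 | diethyl {(2E)-5-[(4R)-4-[(tert-butyldimethylsilyl)oxy]-2,6,6-trimethylcyclohex-1-en-1-yl]-3-methylpent-2-en-4-yn-1-yl}phosphonate | CC1=C(C#C/C(C)=C/CP(=O)(OCC)OCC)C(C)(C)C[C@H](O[Si](C)(C)C(C)(C)C)C1 | intermediate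
11 | 2,2-dimethoxyacetaldehyde | COC(OC)C=O | starting material
12 | [(3E,5E)-7,7-dimethoxy-3-methylhepta-3,5-dien-1-yn-1-yl]trimethylsilane | COC(OC)/C=C/C=C(C)/C#C[Si](C)(C)C | intermediate
13 | (2E,4E)-5-methyl-7-(trimethylsilyl)hepta-2,4-dien-6-ynal | O=C/C=C/C=C(C)/C#C[Si](C)(C)C | intermediate
14 | tert-butyl{[(1R)-4-[(3E,5E,7E,9E)-3,10-dimethyl-12-(trimethylsilyl)dodeca-3,5,7,9-tetraene-1,11-diyn-1-yl]-3,5,5-trimethylcyclohex-3-en-1-yl]oxy}dimethylsilane | CC1=C(C#C/C(C)=C/C=C/C=C/C=C(C)/C#C[Si](C)(C)C)C(C)(C)C[C@H](O[Si](C)(C)C(C)(C)C)C1 | intermediate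
15 | (1R)-4-[(3E,5E,7E,9E)-3,10-dimethyldodeca-3,5,7,9-tetraene-1,11-diyn-1-yl]-3,5,5-trimethylcyclohex-3-en-1-ol | CC1=C(C#C/C(C)=C/C=C/C=C/C=C(C)/C#C)C(C)(C)C[C@H](O)C1 | intermediate
16 | prop-2-ynoic acid (propiolic acid) | C#CC(=O)O | starting material
17 | (2E)-2,3-dibromoprop-2-enoic acid | Br/C=C(/Br)C(=O)O | intermediate
18 | (2E,6E,8E,10E,12E)-2-bromo-15-[(4R)-4-hydroxy-2,6,6-trimethylcyclohex-1-en-1-yl]-6,13-dimethylpentadeca-2,6,8,10,12-pentaene-4,14-diynoic acid | CC1=C(C#C/C(C)=C/C=C/C=C/C=C(C)/C#C/C=C(/Br)C(=O)O)C(C)(C)C[C@H](O)C1 | intermediate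
19 | (5Z)-3-bromo-5-{(2E,4E,6E,8E)-11-[(4R)-4-hydroxy-2,6,6-trimethylcyclohex-1-en-1-yl]-2,9-dimethylundeca-2,4,6,8-tetraen-10-yn-1-ylidene}furan-2(5H)-one | CC1=C(C#C/C(C)=C/C=C/C=C/C=C(C)/C=C2C=C(Br)C(=O)O/2)C(C)(C)C[C@H](O)C1 | intermediate
20 | ethynyltrimethylsilane | C#C[Si](C)(C)C | starting material
21 | tert-butyldimethyl{[(1R)-3,5,5-trimethyl-4-[(trimethylsilyl)ethynyl]cyclohex-3-en-1-yl]oxy}silane | CC1=C(C#C[Si](C)(C)C)C(C)(C)C[C@H](O[Si](C)(C)C(C)(C)C)C1 | intermediate
22 | (1R)-4-ethynyl-3,5,5-trimethylcyclohex-3-en-1-ol | CC1=C(C#C)C(C)(C)C[C@H](O)C1 | intermediate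
23 | (1S,3S,6S)-6-ethynyl-1,5,5-trimethyl-7-oxabicyclo[4.1.0]heptan-3-ol | C#C[C@@]1(O2)C(C)(C)C[C@H](O)C[C@@]12C | intermediate
24 | (1S,2R,4S)-1-ethynyl-2,6,6-trimethylcyclohexane-1,2,4-triol | C#C[C@@]1(O)C(C)(C)C[C@H](O)C[C@@]1(C)O | intermediate
25 | (1R,2R,4S)-2,6,6-trimethyl-1-[(E)-2-(tributylstannyl)ethenyl]cyclohexane-1,2,4-triol | CCCC[Sn](CCCC)(CCCC)/C=C/[C@@]1(O)C(C)(C)C[C@H](O)C[C@@]1(C)O | intermediate
26 | (5Z)-5-{(2E,4E,6E,8E)-11-[(4R)-4-hydroxy-2,6,6-trimethylcyclohex-1-en-1-yl]-2,9-dimethylundeca-2,4,6,8-tetraen-10-yn-1-ylidene}-3-{(E)-2-[(1R,2R,4S)-1,2,4-trihydroxy-2,6,6-trimethylcyclohexyl]ethenyl}furan-2(5H)-one | CC1=C(C#C/C(C)=C/C=C/C=C/C=C(C)/C=C2C=C(/C=C/[C@@]3(O)C(C)(C)C[C@H](O)C[C@@]3(C)O)C(=O)O/2)C(C)(C)C[C@H](O)C1 | target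

## Step count and least certain steps

Total step count: 18. Longest linear sequence: 9 steps (steps 3, 4, 5, 6, 7, 9, 10, 12, 18, from 4 to 26).

Step 12 (key step).
- What may go wrong: a second Sonogashira coupling at the C3 bromide of the product, oxidative homocoupling of the terminal alkyne, incomplete or 6-endo cyclisation, and decomposition of the terminal polyenyne before it couples. All follow from running coupling and cyclisation in one flask with one catalyst system.
- Fallback (sets out from 15 and 17, returns at 19): the two events are separated. Compound 17 would be esterified (MeOH, cat. H2SO4, 50 °C) to methyl (2E)-2,3-dibromoprop-2-enoate F1, which cannot cyclise. A plain Sonogashira coupling with 15 (Pd(PPh3)4, CuI, i-Pr2NH, THF, 0 °C) would then be optimised on its own to give methyl (2E,6E,8E,10E,12E)-2-bromo-15-[(4R)-4-hydroxy-2,6,6-trimethylcyclohex-1-en-1-yl]-6,13-dimethylpentadeca-2,6,8,10,12-pentaene-4,14-diynoate F2. Saponification (LiOH, THF/H2O, 0 °C) would give 18 as an isolated acid, and AgNO3 (10 mol%) in acetone at rt would close ring C by anti 5-exo-dig addition to 19.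

Step 15.
- What may go wrong: poor facial control or no reaction. Direction needs the C3 hydroxyl pseudoaxial, where it is 1,3-syn to an axial methyl of C1; the tetrasubstituted enyne double bond is hindered and electron-poor; oxidation of the secondary alcohol could compete.
- Fallback (sets out from 22, returns at 23): oxygen is delivered from within the molecule and not by a catalyst. Compound 22 would be converted (Boc2O, DMAP, MeCN) into tert-butyl (1R)-4-ethynyl-3,5,5-trimethylcyclohex-3-en-1-yl carbonate F3. Iodine monobromide in toluene at −80 °C would then induce iodocarbonate cyclisation. The carbonyl oxygen tethered at C3 can reach C5 only on its own face, so the iodonium ion must form on the other face, giving 8-ethynyl-8-iodo-1,7,7-trimethyl-2,4-dioxabicyclo[3.3.1]nonan-3-one F4 (carbonate bridging the C3 and C5 oxygens cis, iodine at C6 trans to the new C5–O bond). K2CO3 in MeOH would cleave the carbonate, and the freed C5 alkoxide would displace iodide from the back to give 23, with the epoxide necessarily cis to the C3 hydroxyl.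

Step 18.
- What may go wrong: slow transmetalation of a stannane next to a quaternary carbinol carbon, leading to protodestannylation, homocoupling and light- or heat-induced E/Z isomerisation of the ylidene and polyene during a long reaction.
- Fallback (sets out from 24, returns at 26): the nucleophile is changed from tin to boron. Copper-catalysed formal hydroboration of 24 (CuCl, Xantphos, NaOt-Bu, B2pin2, MeOH, THF, rt; tolerant of free hydroxyls) would give (1R,2R,4S)-2,6,6-trimethyl-1-[(E)-2-(4,4,5,5-tetramethyl-1,3,2-dioxaborolan-2-yl)ethenyl]cyclohexane-1,2,4-triol F5. Suzuki–Miyaura coupling with 19 (PdCl2(dppf), K3PO4, THF/H2O, rt, dark) would give 26.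

Step 7.
- What may go wrong: sluggish oxidative addition at the hindered tetrasubstituted enol triflate, combined with copper-mediated homocoupling of 9 or base-induced isomerisation of its allylic phosphonate.
- Fallback (sets out from 3 and 4, returns at 10): the alkyne is coupled before the phosphonate exists. Sonogashira coupling of 3 with 4 (Pd(PPh3)4, CuI, i-Pr2NH, DMF, rt) would give (2E)-5-[(4R)-4-[(tert-butyldimethylsilyl)oxy]-2,6,6-trimethylcyclohex-1-en-1-yl]-3-methylpent-2-en-4-yn-1-ol F6. An Appel reaction (CBr4, PPh3, CH2Cl2, 0 °C) would give {[(1R)-4-[(3E)-5-bromo-3-methylpent-3-en-1-yn-1-yl]-3,5,5-trimethylcyclohex-3-en-1-yl]oxy}(tert-butyl)dimethylsilane F7. A Michaelis–Arbuzov reaction (P(OEt)3, 90 °C) would give 10. Step 6 is then not needed for this half.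

## Further compounds

F1 | step 12 | methyl (2E)-2,3-dibromoprop-2-enoate | Br/C=C(/Br)C(=O)OC
F2 | step 12 | methyl (2E,6E,8E,10E,12E)-2-bromo-15-[(4R)-4-hydroxy-2,6,6-trimethylcyclohex-1-en-1-yl]-6,13-dimethylpentadeca-2,6,8,10,12-pentaene-4,14-diynoate | CC1=C(C#C/C(C)=C/C=C/C=C/C=C(C)/C#C/C=C(/Br)C(=O)OC)C(C)(C)C[C@H](O)C1
F3 | step 15 | tert-butyl (1R)-4-ethynyl-3,5,5-trimethylcyclohex-3-en-1-yl carbonate | CC1=C(C#C)C(C)(C)C[C@H](OC(=O)OC(C)(C)C)C1
F4 | step 15 | 8-ethynyl-8-iodo-1,7,7-trimethyl-2,4-dioxabicyclo[3.3.1]nonan-3-one (iodine trans to the adjacent carbonate oxygen) | C#C[C@]1(I)C(C)(C)C[C@H]2C[C@]1(C)OC(=O)O2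
F5 | step 18 | (1R,2R,4S)-2,6,6-trimethyl-1-[(E)-2-(4,4,5,5-tetramethyl-1,3,2-dioxaborolan-2-yl)ethenyl]cyclohexane-1,2,4-triol | CC1(C)OB(/C=C/[C@@]2(O)C(C)(C)C[C@H](O)C[C@@]2(C)O)OC1(C)C
F6 | step 7 | (2E)-5-[(4R)-4-[(tert-butyldimethylsilyl)oxy]-2,6,6-trimethylcyclohex-1-en-1-yl]-3-methylpent-2-en-4-yn-1-ol | CC1=C(C#C/C(C)=C/CO)C(C)(C)C[C@H](O[Si](C)(C)C(C)(C)C)C1
F7 | step 7 | {[(1R)-4-[(3E)-5-bromo-3-methylpent-3-en-1-yn-1-yl]-3,5,5-trimethylcyclohex-3-en-1-yl]oxy}(tert-butyl)dimethylsilane | CC1=C(C#C/C(C)=C/CBr)C(C)(C)C[C@H](O[Si](C)(C)C(C)(C)C)C1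
A1 | alternative 1 | safranal (2,6,6-trimethylcyclohexa-1,3-diene-1-carbaldehyde) | O=CC1=C(C)C=CCC1(C)C
A2 | alternative 1 | trimethyl[(2,6,6-trimethylcyclohexa-1,3-dien-1-yl)ethynyl]silane | C[Si](C)(C)C#CC1=C(C)C=CCC1(C)C
A3 | alternative 1 | trimethyl[(6,7,7-trimethyl-2,3-dioxabicyclo[2.2.2]oct-5-en-1-yl)ethynyl]silane, enantiomer leading to ring A | C[Si](C)(C)C#C[C@@]1(OO2)C(C)(C)C[C@H]2C=C1C
A4 | alternative 1 | cis-2,6,6-trimethyl-1-[(trimethylsilyl)ethynyl]cyclohex-2-ene-1,4-diol, enantiomer leading to ring A | C[Si](C)(C)C#C[C@@]1(O)C(C)(C)C[C@H](O)C=C1C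
A5 | alternative 2 | (2E)-1-[(4R)-4-[(tert-butyldimethylsilyl)oxy]-2,6,6-trimethylcyclohex-1-en-1-yl]-4,4-dimethoxy-2-methylbut-2-en-1-one | CC1=C(C(=O)/C(C)=C/C(OC)OC)C(C)(C)C[C@H](O[Si](C)(C)C(C)(C)C)C1
A6 | alternative 2 | tert-butyl{[(1R)-4-[(3E)-5,5-dimethoxy-3-methylpent-3-en-1-yn-1-yl]-3,5,5-trimethylcyclohex-3-en-1-yl]oxy}dimethylsilane | CC1=C(C#C/C(C)=C/C(OC)OC)C(C)(C)C[C@H](O[Si](C)(C)C(C)(C)C)C1
A7 | alternative 3 | (Z)-β-iodo enone: (1E,3Z,8E)-10-[(tert-butyldimethylsilyl)oxy]-1-[(1R,2R,4S)-4-[(tert-butyldimethylsilyl)oxy]-1,2-dihydroxy-2,6,6-trimethylcyclohexyl]-3-iodo-8-methyldeca-1,3,8-trien-5-one | CC(C)(C)[Si](C)(C)OC/C=C(C)/CC(=O)/C=C(I)/C=C/[C@@]1(O)C(C)(C)C[C@H](O[Si](C)(C)C(C)(C)C)C[C@@]1(C)O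
A8 | alternative 3 | (5Z)-5-[(2E)-4-[(tert-butyldimethylsilyl)oxy]-2-methylbut-2-en-1-ylidene]-3-{(E)-2-[(1R,2R,4S)-4-[(tert-butyldimethylsilyl)oxy]-1,2-dihydroxy-2,6,6-trimethylcyclohexyl]ethenyl}furan-2(5H)-one | CC(C)(C)[Si](C)(C)OC/C=C(C)/C=C1C=C(/C=C/[C@@]2(O)C(C)(C)C[C@H](O[Si](C)(C)C(C)(C)C)C[C@@]2(C)O)C(=O)O/1
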